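**Retrosynthetic overview**

1. Locants: C1 lactone C=O, C2, C3 (peroxide CH), C4 (lactone carbinol C), C5 (ring CH2), C6 (chain-bearing peroxide C), C7 (first chain carbon). The strategy rests on the C4–C5 bond of the 1,2-dioxane ring (O, O, C3, C4, C5, C6), which lies across the ring from the O–O bond, between the two peroxy carbons C3 and C6.
2. Target 21 ⇐ iodolactone 20 ⇐ dihydrodioxinylacetic acid 19 (the C1 carboxyl adds to C4 of a C4=C5 alkene) ⇐ 3,6-dihydro-1,2-dioxine 16 ⇐ ring-closing metathesis of the acyclic diallylic peroxide 15.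
3. 15 ⇐ peroxy diol 13 (glycol cleavage, then methylenation, gives the vinyl group on C6) ⇐ SN2 union at C3 of tertiary hydroperoxide 7 with allylic mesylate 12.
4. 7 ⇐ Sharpless epoxide 6 (perhydrolysis with inversion at C6) ⇐ acid 1; 12 ⇐ kinetic resolution of 10 ⇐ aldehyde 8 + Grignard reagent 9. Ring order: the dioxine ring first (step 12), the γ-lactone second (step 15).

Key step: step 12

Remark: the hydroperoxide is alkylated before the glycol is cleaved, so that no free O–O–H group meets the phosphorus ylide of step 11. Stereochemical leakage in steps 2, 4, 5 or 7 shows up as diastereomers of 7, 13 or 16, which chromatography should remove.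

**Route**

Step 1
Reactants: 1 11-phenylundecanoic acid
Product: 2 12-phenyldodecan-2-one
Conditions: MeLi (2.2 equiv), Et2O, 0 °C → rt; then cold aq. HCl
Reagents that add atoms: methyllithium, [Li]C
Why: Methyl ketone synthesis from a carboxylic acid and an organolithium: the dilithium gem-diolate formed from the lithium carboxylate and MeLi does not collapse until the acidic quench, so addition should stop at the ketone.

Step 2
Reactants: 2 12-phenyldodecan-2-one; 3 triethyl phosphonoacetate
Product: 4 ethyl (2E)-3-methyl-13-phenyltridec-2-enoate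
Conditions: NaH, THF, 0 °C → reflux; chromatography to remove the Z isomer
Reagents that add atoms: none
Why: Horner–Wadsworth–Emmons olefination of a methyl ketone should give mainly the E enoate (long chain trans to the ester); the minor Z ester is separated here.

Step 3
Reactants: 4 ethyl (2E)-3-methyl-13-phenyltridec-2-enoate
Product: 5 (2E)-3-methyl-13-phenyltridec-2-en-1-ol
Conditions: i-Bu2AlH (2.2 equiv), CH2Cl2, −78 → 0 °C; aq. potassium sodium tartrate
Reagents that add atoms: none
Why: 1,2-Reduction of an enoate by an aluminium hydride at low temperature should give the allylic alcohol without change of alkene geometry.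

Step 4
Reactants: 5 (2E)-3-methyl-13-phenyltridec-2-en-1-ol
Product: 6 [(2S,3S)-3-methyl-3-(10-phenyldecyl)oxiran-2-yl]methanol
Conditions: Ti(O-i-Pr)4 (cat.), L-(+)-diethyl tartrate (cat.), t-BuOOH, 4 Å molecular sieves, CH2Cl2, −20 °C
Reagents that add atoms: tert-butyl hydroperoxide, CC(C)(C)OO
Why: Sharpless asymmetric epoxidation: with L-(+)-tartrate an E-3,3-disubstituted allylic alcohol of the geraniol type should be epoxidised on the face that gives the (2S,3S)-oxirane, which fixes the future C6 (oxirane C3) and a spectator centre at oxirane C2.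

Step 5
Reactants: 6 [(2S,3S)-3-methyl-3-(10-phenyldecyl)oxiran-2-yl]methanol
Product: 7 (2S,3R)-3-hydroperoxy-3-methyl-13-phenyltridecane-1,2-diol
Conditions: anhydrous H2O2 in Et2O (excess), H3PMo12O40 (cat.), 0 °C → rt
Reagents that add atoms: hydrogen peroxide, OO
Why: Acid-catalysed perhydrolysis of an epoxide: H2O2 should attack the tertiary oxirane carbon (the other carbon is deactivated by the neighbouring C–O bond) with inversion, turning the (3S)-oxirane carbon into the (3R)-hydroperoxide carbon that becomes C6; the untouched C2 carbinol makes any retention product a separable diastereomer.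

Step 6
Reactants: 8 3-[(tert-butyldimethylsilyl)oxy]propanal; 9 isopropenylmagnesium bromide
Product: 10 rac-5-[(tert-butyldimethylsilyl)oxy]-2-methylpent-1-en-3-ol
Conditions: THF, −78 → 0 °C; aq. NH4Cl
Reagents that add atoms: none
Why: Grignard addition of an alkenylmagnesium halide to an unhindered aldehyde should give the racemic allylic alcohol that carries C1–C4.

Step 7
Reactants: 10 rac-5-[(tert-butyldimethylsilyl)oxy]-2-methylpent-1-en-3-ol
Product: 11 (3R)-5-[(tert-butyldimethylsilyl)oxy]-2-methylpent-1-en-3-ol (unreacted enantiomer, recovered)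
Conditions: Ti(O-i-Pr)4, L-(+)-diisopropyl tartrate, t-BuOOH (0.6 equiv), 4 Å molecular sieves, CH2Cl2, −20 °C
Reagents that add atoms: none
Why: Sharpless kinetic resolution: with L-(+)-tartrate the (S)-alcohol should be epoxidised faster, so the (R)-alcohol should be recovered in high enantiomeric purity once conversion passes one half; this fixes C3 ahead of its later inversion.

Step 8
Reactants: 11 (3R)-5-[(tert-butyldimethylsilyl)oxy]-2-methylpent-1-en-3-ol
Product: 12 (3R)-5-[(tert-butyldimethylsilyl)oxy]-2-methylpent-1-en-3-yl methanesulfonate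
Conditions: (MeSO2)2O, Et3N, CH2Cl2, −20 °C; cold aqueous work-up, used at once
Reagents that add atoms: methanesulfonic anhydride, CS(=O)(=O)OS(C)(=O)=O
Why: O-Sulfonylation leaves the C–O bond and hence the configuration untouched, and the anhydride avoids chloride ion, which could displace the allylic sulfonate.

Step 9
Reactants: 7 (2S,3R)-3-hydroperoxy-3-methyl-13-phenyltridecane-1,2-diol; 12 (3R)-5-[(tert-butyldimethylsilyl)oxy]-2-methylpent-1-en-3-yl methanesulfonate
Product: 13 (2S,3R)-3-{[(3S)-5-[(tert-butyldimethylsilyl)oxy]-2-methylpent-1-en-3-yl]peroxy}-3-methyl-13-phenyltridecane-1,2-diol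
Conditions: CsOH·H2O (1 equiv), DMF, −20 → 0 °C
Reagents that add atoms: none
Why: Williamson-type O-alkylation of a hydroperoxide (SN2 displacement of a sulfonate by an alkylperoxide anion): the hydroperoxide (pKa about 12–13) is deprotonated in preference to the diol, and its unhindered terminal oxygen should attack C3 with inversion, (R)-mesylate to (S)-peroxide, in a polar aprotic medium that disfavours ionisation.

Step 10
Reactants: 13 (2S,3R)-3-{[(3S)-5-[(tert-butyldimethylsilyl)oxy]-2-methylpent-1-en-3-yl]peroxy}-3-methyl-13-phenyltridecane-1,2-diol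
Product: 14 (2R)-2-{[(3S)-5-[(tert-butyldimethylsilyl)oxy]-2-methylpent-1-en-3-yl]peroxy}-2-methyl-12-phenyldodecanal
Conditions: NaIO4, THF/aq. pH 7 buffer, 0 °C → rt
Reagents that add atoms: none
Why: Periodate glycol cleavage (Malaprade reaction) removes the terminal carbinol carbon as formaldehyde and leaves an aldehyde (the future C5) on the fully substituted C6, which cannot epimerise; dialkyl peroxide and silyl ether are inert to periodate.

Step 11
Reactants: 14 (2R)-2-{[(3S)-5-[(tert-butyldimethylsilyl)oxy]-2-methylpent-1-en-3-yl]peroxy}-2-methyl-12-phenyldodecanal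
Product: 15 tert-butyldimethylsilyl ether of (3S)-4-methyl-3-{[(3R)-3-methyl-13-phenyltridec-1-en-3-yl]peroxy}pent-4-en-1-ol
Conditions: Ph3PCH3Br, KN(SiMe3)2, THF, 0 °C; then 14, −78 → 0 °C
Reagents that add atoms: methyltriphenylphosphonium bromide, C[P+](c1ccccc1)(c1ccccc1)c1ccccc1.[Br-]
Why: Wittig methylenation of a non-enolisable aldehyde at low temperature should be much faster than attack of the ylide on the dialkyl peroxide, and it places the vinyl group on C6.

Step 12
Reactants: 15 tert-butyldimethylsilyl ether of (3S)-4-methyl-3-{[(3R)-3-methyl-13-phenyltridec-1-en-3-yl]peroxy}pent-4-en-1-ol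
Product: 16 tert-butyldimethylsilyl ether of 2-[(3S,6R)-4,6-dimethyl-6-(10-phenyldecyl)-3,6-dihydro-1,2-dioxin-3-yl]ethanol
Conditions: second-generation Hoveyda–Grubbs catalyst RuCl2(H2IMes)(=CH-C6H4-2-O-i-Pr) (H2IMes = 1,3-dimesitylimidazolidin-2-ylidene; 10 mol %), toluene (0.005 M), 60 °C, Ar purge
Reagents that add atoms: none
Why: Ring-closing olefin metathesis: the ruthenium benzylidene exchanges onto the monosubstituted vinyl group on C6 to give the alkylidene Ru=C5H–C6, this adds across the isopropenyl group in a [2+2] step, and cycloreversion of the ruthenacyclobutane forms the C4=C5 bond and Ru=CH2, which leaves as ethene on turnover. The closest known reaction type is ring-closing metathesis of dialkyl peroxides bearing an alkene on each peroxy carbon to give 3,6-dihydro-1,2-dioxines, together with the closure of tertiary vinyl carbinol derivatives to trisubstituted cycloalkenes. The one ring formed is the six-membered 3,6-dihydro-1,2-dioxine (O, O, C3, C4, C5, C6), closed at C4=C5 opposite the O–O bond by cyclisation of a 4,5-dioxaocta-1,7-diene, and the ring size allows only the Z alkene. No stereocentre is created; C3 and C6 are carried unchanged from 15 under these neutral conditions. The step needs chemoselectivity for intramolecular closure over oligomerisation and over attack on the O–O bond: high dilution, the gauche C–O–O–C preference of peroxides and the fully substituted C6 (Thorpe–Ingold effect) should hold the two alkenes close, and the ruthenium carbene is neither a reductant nor a strong Lewis acid toward the peroxide.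

Step 13
Reactants: 16 tert-butyldimethylsilyl ether of 2-[(3S,6R)-4,6-dimethyl-6-(10-phenyldecyl)-3,6-dihydro-1,2-dioxin-3-yl]ethanol
Product: 17 2-[(3S,6R)-4,6-dimethyl-6-(10-phenyldecyl)-3,6-dihydro-1,2-dioxin-3-yl]ethan-1-ol
Conditions: HF·pyridine, pyridine/THF, 0 °C → rt
Reagents that add atoms: none
Why: Fluoride-mediated cleavage of a primary silyl ether under buffered acidic conditions; basic fluoride sources are avoided because the C3–H of the dihydrodioxine is prone to base-induced Kornblum–DeLaMare fragmentation.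

Step 14
Reactants: 17 2-[(3S,6R)-4,6-dimethyl-6-(10-phenyldecyl)-3,6-dihydro-1,2-dioxin-3-yl]ethan-1-ol
Product: 19 2-[(3S,6R)-4,6-dimethyl-6-(10-phenyldecyl)-3,6-dihydro-1,2-dioxin-3-yl]acetic acid, via dioxinylacetaldehyde 18 (not isolated)
Conditions: TEMPO (cat.), PhI(OAc)2, MeCN/H2O, rt
Reagents that add atoms: water, O
Why: Nitroxyl-catalysed oxidation of a primary alcohol through the aldehyde hydrate to the carboxylic acid runs near neutral pH and should spare the trisubstituted alkene and the O–O bond.

Step 15
Reactants: 19 2-[(3S,6R)-4,6-dimethyl-6-(10-phenyldecyl)-3,6-dihydro-1,2-dioxin-3-yl]acetic acid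
Product: 20 (3R,4S,4aR,7aS)-4-iodo-3,4a-dimethyl-3-(10-phenyldecyl)-3,4,4a,7a-tetrahydrofuro[3,2-c][1,2]dioxin-6(7H)-one (the 5-iodo derivative of the target, iodine trans to the lactone oxygen)
Conditions: I2, aq. NaHCO3, CH2Cl2, 0 °C → rt, dark
Reagents that add atoms: iodine, II
Why: Iodolactonisation: the iodonium ion forms reversibly on C4=C5 and the carboxylate tethered at C3 can reach only C4 on its own face (5-exo, Markovnikov), so the γ-lactone is necessarily cis-fused, the new C4 stereocentre is set by C3, and iodine ends anti on C5.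

Step 16
Reactants: 20 (3R,4S,4aR,7aS)-4-iodo-3,4a-dimethyl-3-(10-phenyldecyl)-3,4,4a,7a-tetrahydrofuro[3,2-c][1,2]dioxin-6(7H)-one
Product: 21 (3R,4aS,7aS)-3,4a-dimethyl-3-(10-phenyldecyl)-3,4,4a,7a-tetrahydrofuro[3,2-c][1,2]dioxin-6(7H)-one (CNP0407146.3)
Conditions: n-Bu3SnH, AIBN (cat.), benzene, 70 °C
Reagents that add atoms: none
Why: Radical chain dehalogenation: the C5 radical formed by iodine abstraction should be quenched by the tin hydride faster than it can displace on the ring O–O bond, whose gauche alignment in the six-membered ring disfavours that 3-exo attack; C5 becomes CH2 and no stereocentre is touched.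

**Compound list**

1 | 11-phenylundecanoic acid | OC(=O)CCCCCCCCCCc1ccccc1 | starting material
2 | 12-phenyldodecan-2-one | CC(=O)CCCCCCCCCCc1ccccc1 | intermediate
3 | triethyl phosphonoacetate | CCOC(=O)CP(=O)(OCC)OCC | starting material
4 | ethyl (2E)-3-methyl-13-phenyltridec-2-enoate | CCOC(=O)/C=C(\C)CCCCCCCCCCc1ccccc1 | intermediate
5 | (2E)-3-methyl-13-phenyltridec-2-en-1-ol | OC/C=C(\C)CCCCCCCCCCc1ccccc1 | intermediate
6 | [(2S,3S)-3-methyl-3-(10-phenyldecyl)oxiran-2-yl]methanol | C[C@@]1(CCCCCCCCCCc2ccccc2)O[C@H]1CO | intermediate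
7 | (2S,3R)-3-hydroperoxy-3-methyl-13-phenyltridecane-1,2-diol | OC[C@H](O)[C@](C)(OO)CCCCCCCCCCc1ccccc1 | intermediate
8 | 3-[(tert-butyldimethylsilyl)oxy]propanal | O=CCCO[Si](C)(C)C(C)(C)C | starting material
9 | isopropenylmagnesium bromide | CC(=C)[Mg]Br | starting material
10 | rac-5-[(tert-butyldimethylsilyl)oxy]-2-methylpent-1-en-3-ol | C=C(C)C(O)CCO[Si](C)(C)C(C)(C)C | intermediate
11 | (3R)-5-[(tert-butyldimethylsilyl)oxy]-2-methylpent-1-en-3-ol | C=C(C)[C@H](O)CCO[Si](C)(C)C(C)(C)C | intermediate
12 | (3R)-5-[(tert-butyldimethylsilyl)oxy]-2-methylpent-1-en-3-yl methanesulfonate | C=C(C)[C@H](OS(C)(=O)=O)CCO[Si](C)(C)C(C)(C)C | intermediate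
13 | (2S,3R)-3-{[(3S)-5-[(tert-butyldimethylsilyl)oxy]-2-methylpent-1-en-3-yl]peroxy}-3-methyl-13-phenyltridecane-1,2-diol | OC[C@H](O)[C@](C)(OO[C@@H](CCO[Si](C)(C)C(C)(C)C)C(C)=C)CCCCCCCCCCc1ccccc1 | intermediate
14 | (2R)-2-{[(3S)-5-[(tert-butyldimethylsilyl)oxy]-2-methylpent-1-en-3-yl]peroxy}-2-methyl-12-phenyldodecanal | O=C[C@](C)(OO[C@@H](CCO[Si](C)(C)C(C)(C)C)C(C)=C)CCCCCCCCCCc1ccccc1 | intermediate
15 | tert-butyldimethylsilyl ether of (3S)-4-methyl-3-{[(3R)-3-methyl-13-phenyltridec-1-en-3-yl]peroxy}pent-4-en-1-ol | C=C[C@](C)(OO[C@@H](CCO[Si](C)(C)C(C)(C)C)C(C)=C)CCCCCCCCCCc1ccccc1 | intermediate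
16 | tert-butyldimethylsilyl ether of 2-[(3S,6R)-4,6-dimethyl-6-(10-phenyldecyl)-3,6-dihydro-1,2-dioxin-3-yl]ethanol | C[C@@]1(CCCCCCCCCCc2ccccc2)C=C(C)[C@H](CCO[Si](C)(C)C(C)(C)C)OO1 | intermediate
17 | 2-[(3S,6R)-4,6-dimethyl-6-(10-phenyldecyl)-3,6-dihydro-1,2-dioxin-3-yl]ethan-1-ol | C[C@@]1(CCCCCCCCCCc2ccccc2)C=C(C)[C@H](CCO)OO1 | intermediate
18 | 2-[(3S,6R)-4,6-dimethyl-6-(10-phenyldecyl)-3,6-dihydro-1,2-dioxin-3-yl]acetaldehyde | C[C@@]1(CCCCCCCCCCc2ccccc2)C=C(C)[C@H](CC=O)OO1 | intermediate
19 | 2-[(3S,6R)-4,6-dimethyl-6-(10-phenyldecyl)-3,6-dihydro-1,2-dioxin-3-yl]acetic acid | C[C@@]1(CCCCCCCCCCc2ccccc2)C=C(C)[C@H](CC(=O)O)OO1 | intermediate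
20 | (3R,4S,4aR,7aS)-4-iodo-3,4a-dimethyl-3-(10-phenyldecyl)-3,4,4a,7a-tetrahydrofuro[3,2-c][1,2]dioxin-6(7H)-one | C[C@@]1(CCCCCCCCCCc2ccccc2)[C@@H](I)[C@]2(C)OC(=O)C[C@@H]2OO1 | intermediate
21 | (3R,4aS,7aS)-3,4a-dimethyl-3-(10-phenyldecyl)-3,4,4a,7a-tetrahydrofuro[3,2-c][1,2]dioxin-6(7H)-one | C[C@@]1(CCCCCCCCCCc2ccccc2)C[C@]2(C)OC(=O)C[C@@H]2OO1 | target

**Step count and risks**

Total: 16 steps. Longest linear sequence: 13 steps (steps 1–5, then 9–16).

Steps most likely to fail:

1. Step 12 (key step). The carbene may load slowly on the vinyl group beside the fully substituted C6 and be consumed by the O–O bond or by intermolecular metathesis before it closes onto the 1,1-disubstituted alkene. Fallback, relay ring-closing metathesis: set out from aldehyde 14. A Wittig reaction with the ylide from (hex-5-en-1-yl)triphenylphosphonium bromide and KN(SiMe3)2 (THF, −78 → 0 °C) should give the relay triene tert-butyldimethyl{[(3S)-4-methyl-3-{[(6Z,8R)-8-methyl-18-phenyloctadeca-1,6-dien-8-yl]peroxy}pent-4-en-1-yl]oxy}silane F1. With the same ruthenium catalyst the carbene loads on the unhindered terminal alkene, expels cyclopentene and is thereby delivered onto C5, from where it closes onto the isopropenyl group. The route is rejoined at 16.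

2. Step 9. Attack of the peroxide anion at the alkene terminus (SN2′), elimination of the mesylate to a diene, or base-induced fragmentation of the β-hydroxy hydroperoxide may outrun direct displacement, with loss of regio- and stereocontrol at C3. Fallback, reversal of roles: set out from mesylate 12. Displacement with the small nucleophile hydrogen peroxide (excess H2O2, CsOH·H2O, DMF/Et2O, −20 °C, inversion) should give (3S)-5-[(tert-butyldimethylsilyl)oxy]-2-methylpent-1-en-3-yl hydroperoxide F2. Used in place of H2O2 in the acid-catalysed opening of epoxy alcohol 6 (H3PMo12O40 cat., Et2O), this alkyl hydroperoxide should add to the tertiary oxirane carbon with inversion. The route is rejoined at 13 and 7 is bypassed.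

3. Step 2. The olefination of a methyl ketone is incompletely E-selective and the geometric isomers may co-elute; Z ester carried forward leads to the C6 epimer. Fallback, stereospecific carbometalation: set out from acid 1. Reduction with LiAlH4 (THF) gives 11-phenylundecan-1-ol F3, and Dess–Martin periodinane (CH2Cl2) gives 11-phenylundecanal F4. Ohira–Bestmann homologation (dimethyl (1-diazo-2-oxopropyl)phosphonate, K2CO3, MeOH) gives 12-phenyldodec-1-yne F5. Zirconium-catalysed syn-carboalumination (Me3Al, cat. (C5H5)2ZrCl2, CH2Cl2) then gives dimethyl[(1E)-2-methyl-12-phenyldodec-1-en-1-yl]alane F6, which after n-BuLi and (CH2O)n should give the E alcohol alone. The route is rejoined at 5.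

Further compounds
F1 | step 12 | tert-butyldimethyl{[(3S)-4-methyl-3-{[(6Z,8R)-8-methyl-18-phenyloctadeca-1,6-dien-8-yl]peroxy}pent-4-en-1-yl]oxy}silane | C=CCCC/C=C\[C@](C)(OO[C@@H](CCO[Si](C)(C)C(C)(C)C)C(C)=C)CCCCCCCCCCc1ccccc1
F2 | step 9 | (3S)-5-[(tert-butyldimethylsilyl)oxy]-2-methylpent-1-en-3-yl hydroperoxide | C=C(C)[C@@H](OO)CCO[Si](C)(C)C(C)(C)C
F3 | step 2 | 11-phenylundecan-1-ol | OCCCCCCCCCCCc1ccccc1
F4 | step 2 | 11-phenylundecanal | O=CCCCCCCCCCCc1ccccc1
F5 | step 2 | 12-phenyldodec-1-yne | C#CCCCCCCCCCCc1ccccc1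
F6 | step 2 | dimethyl[(1E)-2-methyl-12-phenyldodec-1-en-1-yl]alane | C[Al](C)/C=C(\C)CCCCCCCCCCc1ccccc1
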